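The data are simulated from invented constants; the scatter is artificial.

Compare two rates: the rate at which bis adduct forms and the rate at which starting material is used. Let A, M and D be starting material, first product and bis adduct as fractions of the starting material charged. Both steps use partner, so its concentration cancels and the ratio is κM/A, where κ is the second step's rate constant over the first's.

| flask | starting material | partner | scavenger | remark | time |
|---|---|---|---|---|---|
| alder | 0.10 M | 0.80 equiv | 0.80 equiv | run made earlier |  |
| cedar | 0.067 M | 0.80 equiv | 0.80 equiv | run made earlier |  |
| ash | 0.15 M | 0.80 equiv | 0.80 equiv | run made earlier |  |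
| larch | 0.10 M | 0.80 equiv | 1.2 equiv | run made earlier |  |
| blue | 0.10 M | 0.800 equiv | 0.800 equiv | a closed flask charged with all of it at once and left for 4.0 d | 4.0 d |
| grey | 0.10 M | 0.800 equiv | 0.800 equiv | one stirred flow tank at steady state, fed with the mixture as stated, mean residence time 40.0 d |  |
| ochre | 0.10 M (fed, over 2.00 d) | 0.800 equiv | 0.800 equiv | all but starting material at the start; starting material goes in evenly over 2.00 d, the run ends at 4.0 d | 4.0 d |
| green | 0.10 M | 0.800 equiv | 0.800 equiv | a single well-mixed tank run continuously and read at steady state, 4.0 d in it on average |  |

| run | time / d | first product / % | bis adduct / % |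
|---|---|---|---|
| alder | 0.500 | 49.3 | 9.0 |
| alder | 1.04 | 53.1 | 13.6 |
| alder | 1.25 | 53.9 | 12.3 |
| alder | 2.08 | 53.1 | 12.6 |
| alder | 2.50 | 53.1 | 13.5 |
| cedar | 0.208 | 32.1 | 2.2 |
| cedar | 0.625 | 47.9 | 8.6 |
| cedar | 1.04 | 51.3 | 11.2 |
| cedar | 1.67 | 53.3 | 12.8 |
| cedar | 2.50 | 53.0 | 12.7 |
| ash | 0.208 | 44.6 | 6.6 |
| ash | 0.625 | 52.4 | 11.6 |
| ash | 1.04 | 53.4 | 12.8 |
| ash | 1.67 | 54.1 | 13.5 |
| ash | 2.50 | 53.5 | 13.9 |
| larch | 0.208 | 38.0 | 4.3 |
| larch | 0.333 | 45.4 | 7.1 |
| larch | 0.625 | 50.4 | 9.7 |
| larch | 1.25 | 53.0 | 13.2 |
| larch | 2.50 | 52.7 | 12.6 |

(each reading ± 0.5 percentage points)

- for released group the idle adduct is counted in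
- the stated concentrations are those of everything mixed, before any reaction; amounts are the same in each set-up
- the earlier runs were read with a standard deviation of 0.5 percentage points
- reactions considered so far: starting material + partner -> first product + released group; partner + first product -> bis adduct + released group; partner + released group <-> idle adduct; scavenger + released group -> scavenged by-product; released group -> by-product carried off
- the feed brings no volume worth counting
- the earlier runs were made in a closed, stirred flask

1. the set-up with the highest share of first product in all that became first product or bis adduct, at the outlet or at the end ("none" if the first two lie within 2 percentage points) (blue / grey / ochre / green / none)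
2. share of first product in all that became first product or bis adduct, at the outlet or at the end, blue
3. share of first product in all that became first product or bis adduct, at the outlet or at the end, grey
4. share of first product in all that became first product or bis adduct, at the outlet or at the end, ochre
5. share of first product in all that became first product or bis adduct, at the outlet or at the end, green

1. I average the last readings of the runs: M = 53.1% and D = 13.2%. Partner used, M + 2D, is 0.795 against 0.800 equiv charged, so I treat partner as the limiting reagent.

2. I treat D as a correction. With a = 1 − M − D = 33.7%, taking M as 1 − A gives κ = 0.311. Subtracting the first product lost to bis adduct raises this to 0.354, the selectivity factor.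

3. I expect blue to repeat the runs' end, with a share of 80.1%.

4. A stirred tank holds outlet M/A throughout, so D/M = κ(M + D)/A and the share is f = 1/(1 + κx), with x = (M + D)/A. For grey I take partner as used, since 40.0 d is far longer than the 2.08 d of alder's flat readings. Then M + D = 0.800/(2 − f), and iterating gives 65.9%.

5. The forecast names blue, with 80.3% for blue, 66.7% for grey, 67% for ochre and 69.3% for green. On ochre it reasons: “slow feed puts starting material into excess partner, which favours bis”. Its grey figure is a little above mine.

The flasks give 80.1% for blue, 66.2% for grey, 65.0% for ochre and 68.8% for green, so blue leads.

    starting material + partner → first product + released group (k = 0.0370 L mol⁻¹ min⁻¹)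
    partner + first product → bis adduct + released group (k = 0.0130 L mol⁻¹ min⁻¹)
    partner + released group ⇌ idle adduct, settled at all times (K = 5.00 L mol⁻¹)
    scavenger + released group → scavenged by-product (k = 2.00 L mol⁻¹ min⁻¹)
    released group → by-product carried off (k = 0.00130 min⁻¹)

With grey's outlet contents, f gives 66.0%. For the neighbour of blue with 0.200 equiv of partner, κ gives D = 0.737%, and that flask holds 0.732%. In blue the first step had done half of its turnover by 0.129 d, and partner was down to 0.212% of its charge at 2.00 d. At 4.00 d first product stood at 53.4% and bis adduct at 13.3%, beside 33.3% of starting material.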